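**Plan**

1. Retrosynthesis: remove the C10–C11 epoxide oxygen and the three ester C–O bonds; cut C10=C11 (cross-metathesis), C8–C9 (allylation) and C7=C14 (α-methylenation); remove the C4–C5 epoxide oxygen and the C4–CH3 bond; then take C4 out of the carbocycle (cut C3–C4 and C4–C5).
2. Enabling feature: with the C4–C5 epoxide removed, C3(O)–C4(Me)=C5 is an allyl unit whose central carbon C4 can be inserted as a carbene carbon between C3 and C5 of a cyclopentene (C1, C2, C3, C5, C6), and the cis oxygen on C2 can deliver the oxygen to C3.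
3. Forward, ring: Pd allylic alkylation, selenolactonisation/elimination and reduction give the cis cyclopentenol; CBr2 adds across C3=C5; Ag(I) opens the bicyclo[3.1.0]hexane to the six-membered ring while the C2 Boc carbonate closes a cyclic carbonate on C3.
4. Forward, rest: methyl at C4, acetate at O–C3, directed epoxidation, angelate at O–C2; the side chain is then grown from the C8 aldehyde (C14, then C9/C10, then C11 and its methyls), the second angelate is added and C10=C11 is epoxidised last.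
5. Stereochemistry: C1 from the stereoconvergent allylic alkylation; C2 from cis-lactonisation; C3 from the tether in the key step; C4/C5 from hydroxyl-directed epoxidation; C8 and C10 from reagent control (allylborane, chiral dioxirane).

Key step: step 7

Remarks:
- Locants follow the target. Carbocycle: C1 (side chain), C2 (OAng), C3 (OAc), C4 (Me), C5, C6. Side chain: C7 (=C14H2), C8 (OAng), C9, C10–C11 (epoxide). TBS = tert-butyldimethylsilyl; Ang = (Z)-2-methylbut-2-enoyl.
- Assumption: the (S,S)-DACH-phenyl ligand is taken to give (R)-3 (from the (R,R)-ligand giving the (S)-malonate with 3-acetoxycycloalkenes); the ligand hand that gives (R)-3 is the one meant.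
- Metal alkoxides that are only protonated on work-up are not numbered.

Step 1
Reactants: 1 (±)-cyclopent-2-en-1-yl acetate; 2 dimethyl malonate
Product: 3 dimethyl (R)-2-(cyclopent-2-en-1-yl)malonate
Conditions: NaH, (n-Hex)4NBr, [Pd(allyl)Cl]2 (cat.), (S,S)-DACH-phenyl ligand (cat.), CH2Cl2, 0 °C to rt
Reagents that add atoms: none
Why: Tsuji–Trost asymmetric allylic alkylation; both enantiomers of 1 ionise to the same meso π-allyl palladium complex and the chiral pocket should direct the malonate to one terminus, which sets C1 stereoconvergently.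

Step 2
Reactants: 3 dimethyl (R)-2-(cyclopent-2-en-1-yl)malonate
Product: 5 (S)-2-(cyclopent-2-en-1-yl)acetic acid, via malonic acid 4 (not isolated)
Conditions: KOH, MeOH/H2O, reflux; HCl to pH 1; then neat, 160 °C
Reagents that add atoms: potassium hydroxide, [K+].[OH-]
Why: Saponification and thermal decarboxylation of the malonic acid (malonic ester sequence); C1 is not enolisable, so its configuration should be kept (the descriptor changes only by priority).

Step 3
Reactants: 5 (S)-2-(cyclopent-2-en-1-yl)acetic acid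
Product: 7 (3aS,6aR)-3,3a,4,6a-tetrahydro-2H-cyclopenta[b]furan-2-one, via selenolactone 6 (not isolated)
Conditions: PhSeCl, CH2Cl2, −78 °C; then 30% H2O2, THF, 0 °C to rt
Reagents that add atoms: none
Why: Phenylselenolactonisation is an anti addition in which the carboxylate can only close a cis-fused γ-lactone, so O–C2 is set cis to the C1 arm; selenoxide syn-elimination runs away from the oxygen-bearing carbon and should give the C3=C5 alkene.

Step 4
Reactants: 7 (3aS,6aR)-3,3a,4,6a-tetrahydro-2H-cyclopenta[b]furan-2-one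
Product: 8 (1R,5S)-5-(2-hydroxyethyl)cyclopent-2-en-1-ol
Conditions: LiAlH4, THF, 0 °C
Reagents that add atoms: none
Why: Hydride reduction of the lactone to the diol; no stereocentre is touched and the isolated alkene is inert.

Step 5
Reactants: 8 (1R,5S)-5-(2-hydroxyethyl)cyclopent-2-en-1-ol
Product: 10 tert-butyl (1R,5S)-5-[2-(tert-butyldimethylsilyloxy)ethyl]cyclopent-2-en-1-yl carbonate, via mono-TBS ether 9 (not isolated)
Conditions: TBSCl (1.05 equiv), Et3N, DMAP (cat.), CH2Cl2, 0 °C; then Boc2O, rt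
Reagents that add atoms: tert-butyldimethylsilyl chloride, CC(C)(C)[Si](C)(C)Cl; di-tert-butyl dicarbonate, CC(C)(C)OC(=O)OC(=O)OC(C)(C)C
Why: The primary hydroxyl should silylate selectively at 0 °C; the remaining allylic secondary hydroxyl is then converted to its tert-butyl carbonate by DMAP-catalysed acylation in the same flask.

Step 6
Reactants: 10 tert-butyl (1R,5S)-5-[2-(tert-butyldimethylsilyloxy)ethyl]cyclopent-2-en-1-yl carbonate
Product: 11 tert-butyl 6,6-dibromo-3-[2-(tert-butyldimethylsilyloxy)ethyl]bicyclo[3.1.0]hexan-2-yl carbonate (2,3-cis; CBr2 bridge anti to both substituents)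
Conditions: CHBr3, 50% aq. NaOH, BnEt3NCl (cat.), CH2Cl2, rt
Reagents that add atoms: bromoform, BrC(Br)Br
Why: Phase-transfer [2+1] addition of dibromocarbene to the only alkene, expected anti to the two cis substituents; the facial outcome does not matter because the cyclopropane stereocentres are erased in step 7.

Step 7
Reactants: 11 tert-butyl 6,6-dibromo-3-[2-(tert-butyldimethylsilyloxy)ethyl]bicyclo[3.1.0]hexan-2-yl carbonate
Product: 14 (3aR,4S,7aR)-7-bromo-4-[2-(tert-butyldimethylsilyloxy)ethyl]-3a,4,5,7a-tetrahydro-1,3-benzodioxol-2-one, via bromoallyl cation 12 (not isolated), via tert-butoxydioxolanylium ion 13 (not isolated)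
Conditions: AgOTf, 2,6-di-tert-butyl-4-methylpyridine, CH2Cl2, rt to 40 °C
Reagents that add atoms: none
Why: Ag(I) abstracts the endo bromide while the C3–C5 cyclopropane bond opens in a disrotatory 2π-electrocyclic manner, so the five-membered ring becomes the six-membered 2-bromocyclohex-2-enyl cation 12 with the former carbene carbon as C4. The carbonyl oxygen of the C2 tert-butyl carbonate then adds to the C3 terminus and 13 loses 2-methylpropene to leave the cyclic carbonate. The closest known reaction type is the silver-promoted electrocyclic ring opening of ring-fused gem-dibromocyclopropanes with capture of the allyl cation by a tethered heteroatom nucleophile, combined with Boc-carbonate participation at cationic carbon as in iodocarbonate cyclisation. The carbocycle arises by ring expansion and the carbonate ring by 5-exo-trig closure; the new stereocentre C3 is set cis to C2 because the short tether can only reach the face that carries O–C2. The step needs C3-over-C5 regioselectivity and one face, both secured by intramolecular delivery from O–C2 (the silyl ether is remote and hindered), while the hindered pyridine takes up the proton released with 2-methylpropene so that Boc and TBS survive until ionisation. Both cyclopropane diastereomers of 11 should converge on cation 12.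

Step 8
Reactants: 14 (3aR,4S,7aR)-7-bromo-4-[2-(tert-butyldimethylsilyloxy)ethyl]-3a,4,5,7a-tetrahydro-1,3-benzodioxol-2-one
Product: 16 (1R,2S,6S)-6-[2-(tert-butyldimethylsilyloxy)ethyl]-3-methylcyclohex-3-ene-1,2-diol, via bromo diol 15 (not isolated)
Conditions: K2CO3, MeOH, rt; evaporate; then trimethylboroxine, Pd(dppf)Cl2 (5 mol%), dioxane/H2O, 90 °C
Reagents that add atoms: trimethylboroxine, CB1OB(C)OB(C)O1
Why: Methanolysis removes the cyclic carbonate first, so that Pd(0) meets no allylic carbonate leaving group; Suzuki–Miyaura methylation of the alkenyl bromide then installs the C4 methyl without touching a stereocentre.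

Step 9
Reactants: 16 (1R,2S,6S)-6-[2-(tert-butyldimethylsilyloxy)ethyl]-3-methylcyclohex-3-ene-1,2-diol
Product: 18 (1S,5S,6R)-6-hydroxy-2-methyl-5-[2-(tert-butyldimethylsilyloxy)ethyl]cyclohex-2-en-1-yl acetate, via stannylene acetal 17 (not isolated)
Conditions: Bu2SnO, toluene, reflux (−H2O); then AcCl, 0 °C
Reagents that add atoms: acetyl chloride, CC(Cl)=O
Why: Stannylene-acetal-mediated monoacylation of a cis-diol activates the equatorial oxygen; in the half-chair with the C1 arm equatorial, O–C2 is axial and the allylic O–C3 pseudo-equatorial, so the acetate should go to O–C3.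

Step 10
Reactants: 18 (1S,5S,6R)-6-hydroxy-2-methyl-5-[2-(tert-butyldimethylsilyloxy)ethyl]cyclohex-2-en-1-yl acetate
Product: 19 (1S,2R,3R,4R,6S)-3-hydroxy-1-methyl-4-[2-(tert-butyldimethylsilyloxy)ethyl]-7-oxabicyclo[4.1.0]heptan-2-yl acetate
Conditions: VO(acac)2 (cat.), t-BuOOH (decane), CH2Cl2, 0 °C to rt
Reagents that add atoms: tert-butyl hydroperoxide, CC(C)(C)OO
Why: Vanadium-catalysed hydroxyl-directed epoxidation; the axial homoallylic C2 hydroxyl binds the metal and should deliver oxygen to its own face of C4=C5, setting C4 and C5 cis to O–C2 and O–C3.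

Step 11
Reactants: 19 (1S,2R,3R,4R,6S)-3-hydroxy-1-methyl-4-[2-(tert-butyldimethylsilyloxy)ethyl]-7-oxabicyclo[4.1.0]heptan-2-yl acetate
Product: 20 (1S,2R,3R,4R,6S)-2-acetoxy-1-methyl-4-[2-(tert-butyldimethylsilyloxy)ethyl]-7-oxabicyclo[4.1.0]heptan-3-yl (Z)-2-methylbut-2-enoate
Conditions: angelic acid, 2,4,6-Cl3C6H2COCl, Et3N, toluene, rt (filter Et3N·HCl); then 19, toluene, 75 °C
Reagents that add atoms: angelic acid, C/C=C(/C)C(=O)O
Why: Yamaguchi-type mixed-anhydride esterification without DMAP, the protocol known to give angelates without Z-to-E isomerisation; the salt-free, amine-buffered medium should spare the epoxide.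

Step 12
Reactants: 20 (1S,2R,3R,4R,6S)-2-acetoxy-1-methyl-4-[2-(tert-butyldimethylsilyloxy)ethyl]-7-oxabicyclo[4.1.0]heptan-3-yl (Z)-2-methylbut-2-enoate
Product: 21 (1S,2R,3R,4R,6S)-2-acetoxy-4-(2-hydroxyethyl)-1-methyl-7-oxabicyclo[4.1.0]heptan-3-yl (Z)-2-methylbut-2-enoate
Conditions: TBAF, AcOH (1:1), THF, 0 °C to rt
Reagents that add atoms: none
Why: Acetic-acid-buffered fluoride desilylation of the primary silyl ether; the esters and the epoxide should tolerate these near-neutral conditions.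

Step 13
Reactants: 21 (1S,2R,3R,4R,6S)-2-acetoxy-4-(2-hydroxyethyl)-1-methyl-7-oxabicyclo[4.1.0]heptan-3-yl (Z)-2-methylbut-2-enoate
Product: 22 (1S,2R,3R,4S,6S)-2-acetoxy-1-methyl-4-(2-oxoethyl)-7-oxabicyclo[4.1.0]heptan-3-yl (Z)-2-methylbut-2-enoate
Conditions: Dess–Martin periodinane, NaHCO3, CH2Cl2, 0 °C to rt
Reagents that add atoms: none
Why: Buffered Dess–Martin oxidation of the primary alcohol to the C8 aldehyde; the α-carbon C7 is a CH2, so no stereocentre is at risk.

Step 14
Reactants: 22 (1S,2R,3R,4S,6S)-2-acetoxy-1-methyl-4-(2-oxoethyl)-7-oxabicyclo[4.1.0]heptan-3-yl (Z)-2-methylbut-2-enoate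
Product: 23 (1S,2R,3R,4S,6S)-2-acetoxy-1-methyl-4-(3-oxoprop-1-en-2-yl)-7-oxabicyclo[4.1.0]heptan-3-yl (Z)-2-methylbut-2-enoate
Conditions: 37% aq. CH2O, pyrrolidine (20 mol%), EtCO2H (20 mol%), i-PrOH, 45 °C
Reagents that add atoms: formaldehyde, C=O
Why: Amine/acid-catalysed Mannich condensation and elimination (α-methylenation of an aldehyde) installs C14 at C7 under mild conditions that the esters and epoxide should survive.

Step 15
Reactants: 23 (1S,2R,3R,4S,6S)-2-acetoxy-1-methyl-4-(3-oxoprop-1-en-2-yl)-7-oxabicyclo[4.1.0]heptan-3-yl (Z)-2-methylbut-2-enoate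
Product: 24 (1S,2R,3R,4S,6S)-2-acetoxy-4-[(3S)-3-hydroxyhexa-1,5-dien-2-yl]-1-methyl-7-oxabicyclo[4.1.0]heptan-3-yl (Z)-2-methylbut-2-enoate
Conditions: (−)-Ipc2BOMe (from (+)-α-pinene), allylMgBr, Et2O, −78 °C to rt; then 23, −100 to −78 °C; then HOCH2CH2NH2, rt
Reagents that add atoms: allylmagnesium bromide, C=CC[Mg]Br
Why: Brown allylation through a chair transition state; the allylborane from (+)-α-pinene adds to the Si face of aldehydes (as with benzaldehyde giving the S alcohol) and should set 8S under reagent control. The esters are inert at this temperature and the non-oxidative work-up avoids base and peroxide.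

Step 16
Reactants: 24 (1S,2R,3R,4S,6S)-2-acetoxy-4-[(3S)-3-hydroxyhexa-1,5-dien-2-yl]-1-methyl-7-oxabicyclo[4.1.0]heptan-3-yl (Z)-2-methylbut-2-enoate
Product: 25 (1S,2R,3R,4S,6S)-2-acetoxy-4-[(3S)-3-hydroxy-6-methylhepta-1,5-dien-2-yl]-1-methyl-7-oxabicyclo[4.1.0]heptan-3-yl (Z)-2-methylbut-2-enoate
Conditions: second-generation Ru benzylidene catalyst (5 mol%), 2-methyl-2-butene/CH2Cl2, 35 °C
Reagents that add atoms: 2-methyl-2-butene, CC=C(C)C
Why: Olefin cross-metathesis of the terminal alkene with 2-methyl-2-butene gives the prenyl-type C10=C11 alkene; the 1,1-disubstituted C7=C14 alkene and the conjugated angelate alkene are poor metathesis partners.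

Step 17
Reactants: 25 (1S,2R,3R,4S,6S)-2-acetoxy-4-[(3S)-3-hydroxy-6-methylhepta-1,5-dien-2-yl]-1-methyl-7-oxabicyclo[4.1.0]heptan-3-yl (Z)-2-methylbut-2-enoate
Product: 26 (1S,2R,3R,4S,6S)-2-acetoxy-1-methyl-4-{(3S)-6-methyl-3-[(Z)-2-methylbut-2-enoyloxy]hepta-1,5-dien-2-yl}-7-oxabicyclo[4.1.0]heptan-3-yl (Z)-2-methylbut-2-enoate
Conditions: angelic acid, 2,4,6-Cl3C6H2COCl, Et3N, toluene, rt (filter Et3N·HCl); then 25, toluene, 60 °C
Reagents that add atoms: angelic acid, C/C=C(/C)C(=O)O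
Why: The same DMAP-free Yamaguchi-type angeloylation, here on the less hindered C8 hydroxyl; acylating before the last epoxidation avoids cyclisation of a free hydroxy epoxide.

Step 18
Reactants: 26 (1S,2R,3R,4S,6S)-2-acetoxy-1-methyl-4-{(3S)-6-methyl-3-[(Z)-2-methylbut-2-enoyloxy]hepta-1,5-dien-2-yl}-7-oxabicyclo[4.1.0]heptan-3-yl (Z)-2-methylbut-2-enoate
Product: 27 CNP0316628.1, (1S,2R,3R,4S,6S)-2-acetoxy-4-{(3S)-4-[(2S)-3,3-dimethyloxiran-2-yl]-3-[(Z)-2-methylbut-2-enoyloxy]but-1-en-2-yl}-1-methyl-7-oxabicyclo[4.1.0]heptan-3-yl (Z)-2-methylbut-2-enoate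
Conditions: L-fructose-derived ketone (ent-Shi ketone, 0.3 equiv), Oxone, K2CO3, n-Bu4NHSO4 (cat.), MeCN/dimethoxymethane/aq. borate–EDTA buffer, 0 °C
Reagents that add atoms: potassium peroxymonosulfate (Oxone), [K+].[O-]S(=O)(=O)OO
Why: Shi epoxidation by a chiral dioxirane through a spiro transition state; the electron-rich trisubstituted C10=C11 alkene should react well before the 1,1-disubstituted allylic-ester alkene and the conjugated angelate alkenes. The D-fructose-derived ketone gives the R epoxide from R–CH2–CH=CMe2 olefins, so its enantiomer is used to set 10S.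

**Compound list**

1 | (±)-cyclopent-2-en-1-yl acetate | CC(=O)OC1C=CCC1 | starting material
2 | dimethyl malonate | COC(=O)CC(=O)OC | starting material
3 | dimethyl (R)-2-(cyclopent-2-en-1-yl)malonate | COC(=O)C(C(=O)OC)[C@@H]1CCC=C1 | intermediate
4 | (R)-2-(cyclopent-2-en-1-yl)malonic acid (not isolated) | OC(=O)C(C(=O)O)[C@@H]1CCC=C1 | intermediate
5 | (S)-2-(cyclopent-2-en-1-yl)acetic acid | OC(=O)C[C@@H]1CCC=C1 | intermediate
6 | cis-fused 6-(phenylselanyl)hexahydro-2H-cyclopenta[b]furan-2-one, selenium trans to the ring oxygen (not isolated) | O=C1C[C@@H]2CC[C@@H]([Se]c3ccccc3)[C@@H]2O1 | intermediate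
7 | (3aS,6aR)-3,3a,4,6a-tetrahydro-2H-cyclopenta[b]furan-2-one | O=C1C[C@@H]2CC=C[C@@H]2O1 | intermediate
8 | (1R,5S)-5-(2-hydroxyethyl)cyclopent-2-en-1-ol | OCC[C@@H]1CC=C[C@@H]1O | intermediate
9 | (1R,5S)-5-[2-(tert-butyldimethylsilyloxy)ethyl]cyclopent-2-en-1-ol (not isolated) | CC(C)(C)[Si](C)(C)OCC[C@@H]1CC=C[C@@H]1O | intermediate
10 | tert-butyl (1R,5S)-5-[2-(tert-butyldimethylsilyloxy)ethyl]cyclopent-2-en-1-yl carbonate | CC(C)(C)[Si](C)(C)OCC[C@@H]1CC=C[C@@H]1OC(=O)OC(C)(C)C | intermediate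
11 | tert-butyl 6,6-dibromo-3-[2-(tert-butyldimethylsilyloxy)ethyl]bicyclo[3.1.0]hexan-2-yl carbonate, 2,3-cis, CBr2 bridge anti | CC(C)(C)[Si](C)(C)OCC[C@@H]1C[C@H]2C(Br)(Br)[C@H]2[C@@H]1OC(=O)OC(C)(C)C | intermediate
12 | 2-bromo-6-(tert-butoxycarbonyloxy)-5-[2-(tert-butyldimethylsilyloxy)ethyl]cyclohex-2-en-1-ylium, allyl cation (not isolated) | CC(C)(C)[Si](C)(C)OCC[C@@H]1C[CH+]C(Br)=C[C@@H]1OC(=O)OC(C)(C)C | intermediate
13 | cis-fused 2-tert-butoxy-1,3-dioxolan-2-ylium ion on the bromocyclohexene (not isolated) | CC(C)(C)[Si](C)(C)OCC[C@@H]1CC=C(Br)[C@@H]2O[C+](OC(C)(C)C)O[C@H]12 | intermediate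
14 | (3aR,4S,7aR)-7-bromo-4-[2-(tert-butyldimethylsilyloxy)ethyl]-3a,4,5,7a-tetrahydro-1,3-benzodioxol-2-one | CC(C)(C)[Si](C)(C)OCC[C@@H]1CC=C(Br)[C@@H]2OC(=O)O[C@H]12 | intermediate
15 | (1R,2R,6S)-3-bromo-6-[2-(tert-butyldimethylsilyloxy)ethyl]cyclohex-3-ene-1,2-diol (not isolated) | CC(C)(C)[Si](C)(C)OCC[C@@H]1CC=C(Br)[C@H](O)[C@@H]1O | intermediate
16 | (1R,2S,6S)-6-[2-(tert-butyldimethylsilyloxy)ethyl]-3-methylcyclohex-3-ene-1,2-diol | CC(C)(C)[Si](C)(C)OCC[C@@H]1CC=C(C)[C@H](O)[C@@H]1O | intermediate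
17 | 2,2-dibutyl-1,3,2-dioxastannolane (stannylene acetal) of diol 16 (not isolated) | CC(C)(C)[Si](C)(C)OCC[C@@H]1CC=C(C)[C@@H]2O[Sn](CCCC)(CCCC)O[C@H]12 | intermediate
18 | (1S,5S,6R)-6-hydroxy-2-methyl-5-[2-(tert-butyldimethylsilyloxy)ethyl]cyclohex-2-en-1-yl acetate | CC(C)(C)[Si](C)(C)OCC[C@@H]1CC=C(C)[C@H](OC(C)=O)[C@@H]1O | intermediate
19 | (1S,2R,3R,4R,6S)-3-hydroxy-1-methyl-4-[2-(tert-butyldimethylsilyloxy)ethyl]-7-oxabicyclo[4.1.0]heptan-2-yl acetate | CC(C)(C)[Si](C)(C)OCC[C@@H]1C[C@@H]2O[C@]2(C)[C@H](OC(C)=O)[C@@H]1O | intermediate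
20 | (1S,2R,3R,4R,6S)-2-acetoxy-1-methyl-4-[2-(tert-butyldimethylsilyloxy)ethyl]-7-oxabicyclo[4.1.0]heptan-3-yl (Z)-2-methylbut-2-enoate | CC(C)(C)[Si](C)(C)OCC[C@@H]1C[C@@H]2O[C@]2(C)[C@H](OC(C)=O)[C@@H]1OC(=O)/C(C)=C\C | intermediate
21 | (1S,2R,3R,4R,6S)-2-acetoxy-4-(2-hydroxyethyl)-1-methyl-7-oxabicyclo[4.1.0]heptan-3-yl (Z)-2-methylbut-2-enoate | OCC[C@@H]1C[C@@H]2O[C@]2(C)[C@H](OC(C)=O)[C@@H]1OC(=O)/C(C)=C\C | intermediate
22 | (1S,2R,3R,4S,6S)-2-acetoxy-1-methyl-4-(2-oxoethyl)-7-oxabicyclo[4.1.0]heptan-3-yl (Z)-2-methylbut-2-enoate | O=CC[C@@H]1C[C@@H]2O[C@]2(C)[C@H](OC(C)=O)[C@@H]1OC(=O)/C(C)=C\C | intermediate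
23 | (1S,2R,3R,4S,6S)-2-acetoxy-1-methyl-4-(3-oxoprop-1-en-2-yl)-7-oxabicyclo[4.1.0]heptan-3-yl (Z)-2-methylbut-2-enoate | C=C(C=O)[C@@H]1C[C@@H]2O[C@]2(C)[C@H](OC(C)=O)[C@@H]1OC(=O)/C(C)=C\C | intermediate
24 | (1S,2R,3R,4S,6S)-2-acetoxy-4-[(3S)-3-hydroxyhexa-1,5-dien-2-yl]-1-methyl-7-oxabicyclo[4.1.0]heptan-3-yl (Z)-2-methylbut-2-enoate | C=C([C@H](CC=C)O)[C@@H]1C[C@@H]2O[C@]2(C)[C@H](OC(C)=O)[C@@H]1OC(=O)/C(C)=C\C | intermediate
25 | (1S,2R,3R,4S,6S)-2-acetoxy-4-[(3S)-3-hydroxy-6-methylhepta-1,5-dien-2-yl]-1-methyl-7-oxabicyclo[4.1.0]heptan-3-yl (Z)-2-methylbut-2-enoate | C=C([C@H](CC=C(C)C)O)[C@@H]1C[C@@H]2O[C@]2(C)[C@H](OC(C)=O)[C@@H]1OC(=O)/C(C)=C\C | intermediate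
26 | (1S,2R,3R,4S,6S)-2-acetoxy-1-methyl-4-{(3S)-6-methyl-3-[(Z)-2-methylbut-2-enoyloxy]hepta-1,5-dien-2-yl}-7-oxabicyclo[4.1.0]heptan-3-yl (Z)-2-methylbut-2-enoate | C=C([C@H](CC=C(C)C)OC(=O)/C(C)=C\C)[C@@H]1C[C@@H]2O[C@]2(C)[C@H](OC(C)=O)[C@@H]1OC(=O)/C(C)=C\C | intermediate
27 | CNP0316628.1, (1S,2R,3R,4S,6S)-2-acetoxy-4-{(3S)-4-[(2S)-3,3-dimethyloxiran-2-yl]-3-[(Z)-2-methylbut-2-enoyloxy]but-1-en-2-yl}-1-methyl-7-oxabicyclo[4.1.0]heptan-3-yl (Z)-2-methylbut-2-enoate | C=C([C@H](C[C@@H]1OC1(C)C)OC(=O)/C(C)=C\C)[C@@H]1C[C@@H]2O[C@]2(C)[C@H](OC(C)=O)[C@@H]1OC(=O)/C(C)=C\C | target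

**Step count and risks**

Total step count: 18. Longest linear sequence: 18 (fully linear from 1 and 2).

Steps most likely to fail:

Step 7. Capture of the allyl cation by the carbonate may lose to proton loss (diene formation), or the Boc group may be cleaved by acid before ionisation. Fallback, from 9 back to 15: the enol-ether variant of the carbene ring expansion, in which C3 is set by hydride and not by a tether. Silylation of 9 (TESCl, imidazole) gives the triethylsilyl ether F1. Hydroboration–oxidation (9-BBN, then NaBO3), with boron expected on the carbon next to the silyloxy carbon, gives the cyclopentanol F2. Dess–Martin oxidation gives the cyclopentanone F3. Kinetic enolisation toward the CH2 side (LDA, TMSCl, −78 °C) gives the trimethylsilyl enol ether F4. Dibromocarbene (CHBr3, KOt-Bu, pentane, −20 °C) gives the siloxy dibromocyclopropane F5, which on warming opens with loss of the silyl bromide to the ring-expanded 2-bromocyclohex-2-enone F6. Luche reduction, with hydride expected anti to the C2 silyloxy group, gives the cis bromo alcohol F7. PPTS in MeOH removes the triethylsilyl group selectively to give 15, which is methylated as in the second stage of step 8.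

Step 9. Discrimination between the two secondary hydroxyls may be poor, or the acetyl group may migrate from O–C3 to O–C2 before step 11. Fallback, from 16 back to 20: the two oxygens are told apart by oxidation state. MnO2 oxidises only the allylic C3 hydroxyl to give the hydroxy enone F8. Its single hydroxyl is angeloylated (mixed-anhydride conditions of step 11) to give the keto angelate F9. Luche reduction, with hydride expected anti to the axial C2 ester, gives the cis allylic alcohol F10. VO(acac)2/t-BuOOH, now directed by the allylic C3 hydroxyl, gives the epoxy alcohol F11. Ac2O/pyridine gives 20.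

Step 11. Acylation of the hindered axial C2 hydroxyl may be slow, which would let Z-to-E isomerisation of the activated angeloyl unit or acetyl migration compete. Fallback, from 19 back to 20: the angelate alkene is built on the substrate. 19 is esterified with 2-[bis(2,2,2-trifluoroethoxy)phosphoryl]propanoic acid (DCC, DMAP; forcing conditions are harmless because no isomerisable alkene is present) to give the phosphonate ester F12. Still–Gennari olefination with acetaldehyde (KHMDS, 18-crown-6, THF, −78 °C) should give the Z-trisubstituted ester 20.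

Further compounds
F1 | step 7 | triethylsilyl ether of 9, (1R,5S)-configured cyclopentene | CC(C)(C)[Si](C)(C)OCC[C@@H]1CC=C[C@@H]1O[Si](CC)(CC)CC
F2 | step 7 | 2-(triethylsilyloxy)-3-[2-(tert-butyldimethylsilyloxy)ethyl]cyclopentan-1-ol, hydroxyl trans to the silyloxy group | CC(C)(C)[Si](C)(C)OCC[C@@H]1CC[C@@H](O)[C@@H]1O[Si](CC)(CC)CC
F3 | step 7 | cis-2-(triethylsilyloxy)-3-[2-(tert-butyldimethylsilyloxy)ethyl]cyclopentan-1-one | CC(C)(C)[Si](C)(C)OCC[C@@H]1CCC(=O)[C@@H]1O[Si](CC)(CC)CC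
F4 | step 7 | trimethylsilyl enol ether of F3 (enol toward the CH2) | CC(C)(C)[Si](C)(C)OCC[C@@H]1CC=C(O[Si](C)(C)C)[C@@H]1O[Si](CC)(CC)CC
F5 | step 7 | 6,6-dibromo-1-(trimethylsilyloxy)bicyclo[3.1.0]hexane from F4 (not isolated) | CC(C)(C)[Si](C)(C)OCC[C@@H]1C[C@H]2C(Br)(Br)[C@@]2(O[Si](C)(C)C)[C@@H]1O[Si](CC)(CC)CC
F6 | step 7 | cis-2-bromo-6-(triethylsilyloxy)-5-[2-(tert-butyldimethylsilyloxy)ethyl]cyclohex-2-en-1-one | CC(C)(C)[Si](C)(C)OCC[C@@H]1CC=C(Br)C(=O)[C@@H]1O[Si](CC)(CC)CC
F7 | step 7 | all-cis 2-bromo-6-(triethylsilyloxy)-5-[2-(tert-butyldimethylsilyloxy)ethyl]cyclohex-2-en-1-ol | CC(C)(C)[Si](C)(C)OCC[C@@H]1CC=C(Br)[C@H](O)[C@@H]1O[Si](CC)(CC)CC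
F8 | step 9 | cis-6-hydroxy-2-methyl-5-[2-(tert-butyldimethylsilyloxy)ethyl]cyclohex-2-en-1-one | CC(C)(C)[Si](C)(C)OCC[C@@H]1CC=C(C)C(=O)[C@@H]1O
F9 | step 9 | cis-3-methyl-2-oxo-6-[2-(tert-butyldimethylsilyloxy)ethyl]cyclohex-3-en-1-yl (Z)-2-methylbut-2-enoate | CC(C)(C)[Si](C)(C)OCC[C@@H]1CC=C(C)C(=O)[C@@H]1OC(=O)/C(C)=C\C
F10 | step 9 | all-cis 2-hydroxy-3-methyl-6-[2-(tert-butyldimethylsilyloxy)ethyl]cyclohex-3-en-1-yl (Z)-2-methylbut-2-enoate | CC(C)(C)[Si](C)(C)OCC[C@@H]1CC=C(C)[C@H](O)[C@@H]1OC(=O)/C(C)=C\C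
F11 | step 9 | all-cis 2-hydroxy-1-methyl-4-[2-(tert-butyldimethylsilyloxy)ethyl]-7-oxabicyclo[4.1.0]heptan-3-yl (Z)-2-methylbut-2-enoate | CC(C)(C)[Si](C)(C)OCC[C@@H]1C[C@@H]2O[C@]2(C)[C@H](O)[C@@H]1OC(=O)/C(C)=C\C
F12 | step 11 | 2-[bis(2,2,2-trifluoroethoxy)phosphoryl]propanoate ester of 19 at O–C2 | CC(C)(C)[Si](C)(C)OCC[C@@H]1C[C@@H]2O[C@]2(C)[C@H](OC(C)=O)[C@@H]1OC(=O)C(C)P(=O)(OCC(F)(F)F)OCC(F)(F)F
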